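The product Q trails in the teal run: at 25.0 h it stands at 4.1 % of the charge of G, and E at 25.8 %. E sits in the share asked, so I draw E's curve first.

| flask | G | J | temperature | remark | time |
|---|---|---|---|---|---|
| teal | 0.11 M | 0.15 M | 10 °C | run made earlier |  |
| green | 0.11 M | 0.24 M | 21 °C | run made earlier |  |
| blue | 0.17 M | 0.11 M | 10 °C | run made earlier |  |
| Tuesday's | 0.11 M | 0.110 M |  | at 25 °C until 10 h, from then on at 5 °C | 30 h |
| Thursday's | 0.11 M | 0.110 M | 5 °C |  | 30 h |
| Sunday's | 0.11 M | 0.110 M | 25 °C |  | 30 h |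

| run | time / h | Q / % | E / % |
|---|---|---|---|
| teal | 1.33 | 0 | 0.6 |
| teal | 4.00 | 0.3 | 3.5 |
| teal | 6.00 | 0.2 | 6.9 |
| teal | 10.0 | 0.5 | 13.7 |
| teal | 15.0 | 1.6 | 20.2 |
| teal | 20.0 | 2.5 | 23.9 |
| teal | 25.0 | 4.1 | 25.8 |
| green | 1.33 | 0 | 5.2 |
| green | 2.50 | 0.9 | 12.4 |
| green | 5.00 | 3.1 | 23.9 |
| green | 6.00 | 4.2 | 26.1 |
| green | 10.0 | 7.3 | 29.2 |
| green | 12.0 | 8.4 | 29.3 |
| blue | 2.00 | 0 | 0.5 |
| blue | 6.00 | 0.2 | 5.7 |
| blue | 12.0 | 0.6 | 13.3 |
| blue | 15.0 | 1.4 | 15.0 |
| blue | 25.0 | 3.4 | 19.2 |

(each reading ± 0.3 percentage points)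

- which flask leads in share of Q in all that became Q or E or D ("all alike" within 1.5 percentage points) (Tuesday's / Thursday's / Sunday's / all alike)
- share of Q in all that became Q or E or D, Tuesday's
- share of Q in all that became Q or E or D, Thursday's
- share of Q in all that became Q or E or D, Sunday's



In the teal run E starts climbing at about 0.0170 /h of the charge, then bends. Of its last two steps of equal time, the second reads 0.514 of the first, so steps shrinking in that way sum to a level of about 27.8 %. The green run has flattened at 29.3 %.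

I replace the slowly falling J by its charge and take the odds of E, its level over the rest, per unit of J. This selectivity factor is 2.57 /M in the teal run and 1.73 /M in the green run. As a test, the blue run, at the teal temperature with less J, should level near 22.0 %; it reads 19.2 % at 25.0 h, still climbing.

Carried along a straight line in temperature, the selectivity factor at 5 °C, Thursday's, is 3.08 /M, and at 25 °C, Sunday's, it is 1.49 /M. With 0.110 M of J, E should level near 25.3 % in Thursday's and 14.1 % in Sunday's. My reckoning gives E, not the share.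

The forecast names Sunday's as leader, with 9 % for Tuesday's, 2.5 % for Thursday's and 16 % for Sunday's, and holds that “J has little effect”; I have let J count.

The flasks give 24.1 % for Tuesday's, 7.05 % for Thursday's and 6.50 % for Sunday's, so Tuesday's leads. In Thursday's at 30.0 h, Z goes on to X 2.9 times as fast as it meets J to give E, and with J at 80.7 % of its charge that makes a factor, for that moment, of 3.85 /M, more than my 3.08 /M. Sunday's holds E at 14.5 % against my 14.1 %, with Q 5.27 % beside D 61.5 % at 30.0 h, while Tuesday's holds Q 11.1 % beside D 20.6 %.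

    X → Q (k = 0.0550 /h, Ea = 108 kJ/mol)
    Z → X (k = 4.40 /h, Ea = 81.0 kJ/mol)
    L → Z (k = 0.650 /h, Ea = 83.0 kJ/mol)
    Q → D (k = 0.250 /h, Ea = 97.0 kJ/mol)
    G → L (k = 1.60 /h, Ea = 80.0 kJ/mol)
    Z + J → E (k = 7.30 /M/h, Ea = 52.0 kJ/mol)
    (constants at 25 °C)

For Thursday's read at 3.0 d, the factor puts E near 25.3 %. That flask holds E at 26.1 %, with L at 2.35 %, and its share is 15.8 %.

The earlier runs and the new flask are simulated for an exercise; the scatter is artificial.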